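**Plan**
- Cuts, in retrosynthetic order: the C5–O and C7–O bonds of ring A (back to C–F); ring C at O1–C8a and C2–C3; the bond from benzofuran C7 to the ketone α-carbon (later C3); the dihydrofuran C2–O bond; the aryl–prenyl bond.
- Enabling feature: on ring A, O1 (at C8a), O5 and O7 occupy the two ortho positions and the para position relative to C4a, the carbon that carries the C4 carbonyl. A 2,4,6-trifluorobenzoyl group, whose two ortho C–F bonds are equivalent, can therefore accept all three oxygens by addition–elimination.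
- Forward order: prenylation of the 3,4-dimethoxyphenol core between OH and OMe, dihydrofuran ring, C7 bromination, Pd α-arylation to join the B-ring block to the trifluorophenyl ketone, ring C by formylation/SNAr, then F → OBn → OH on ring A.
- Stereochemistry: the single stereocentre (benzofuran C2, R) comes from a Shi epoxidation to the (S)-epoxide, which the phenoxide opens with inversion. No later step touches it.

Key step: step 10

Assumption: the enantiomer of the D-fructose-derived Shi ketone (1,2:4,5-di-O-isopropylidene-β-L-erythro-2,3-hexodiulo-2,6-pyranose, accessible from L-sorbose) is treated as a purchasable catalyst.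

**Step 1**
Reactants: 1 3,4-dimethoxyphenol
Product: 2 1,2-dimethoxy-4-(methoxymethoxy)benzene
Conditions: MOMCl, i-Pr2NEt, CH2Cl2, 0 °C → rt
Reagents that add atoms: chloromethyl methyl ether, COCCl
Why: Williamson-type O-alkylation with an α-chloro ether installs an acetal that survives butyllithium and acts as the directing group in step 2.

**Step 2**
Reactants: 2 1,2-dimethoxy-4-(methoxymethoxy)benzene; 3 prenyl bromide (1-bromo-3-methylbut-2-ene)
Product: 5 1,2-dimethoxy-4-(methoxymethoxy)-3-(3-methylbut-2-en-1-yl)benzene, via aryllithium 4 (not isolated)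
Conditions: n-BuLi, THF, 0 °C → rt; CuBr·SMe2 (10 mol%), 3, −78 °C → rt
Reagents that add atoms: prenyl bromide 3, CC(C)=CCBr
Why: Directed ortho-metalation removes the proton flanked by OMOM and OMe through cooperative coordination, and copper-catalysed SN2 allylation at the primary carbon of 3 places the prenyl group at the crowded ortho site that electrophilic prenylation of 1 would avoid.

**Step 3**
Reactants: 5 1,2-dimethoxy-4-(methoxymethoxy)-3-(3-methylbut-2-en-1-yl)benzene
Product: 6 3,4-dimethoxy-2-(3-methylbut-2-en-1-yl)phenol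
Conditions: conc. HCl (cat.), MeOH, 40 °C
Reagents that add atoms: none
Why: Acid-catalysed transacetalisation to methanol is faster than protonation of the trisubstituted olefin, so chroman formation should stay minor under these mild conditions.

**Step 4**
Reactants: 6 3,4-dimethoxy-2-(3-methylbut-2-en-1-yl)phenol
Product: 7 tert-butyl[3,4-dimethoxy-2-(3-methylbut-2-en-1-yl)phenoxy]dimethylsilane
Conditions: TBSCl, imidazole, DMF, rt
Reagents that add atoms: tert-butyldimethylsilyl chloride, CC(C)(C)[Si](C)(C)Cl
Why: Imidazole-promoted silylation masks the p-methoxyphenol, which Oxone would otherwise oxidise, with a group that fluoride removes later without acid.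

**Step 5**
Reactants: 7 tert-butyl[3,4-dimethoxy-2-(3-methylbut-2-en-1-yl)phenoxy]dimethylsilane
Product: 8 tert-butyl(2-{[(2S)-3,3-dimethyloxiran-2-yl]methyl}-3,4-dimethoxyphenoxy)dimethylsilane
Conditions: ent-Shi ketone (30 mol%), Oxone, K2CO3, Bu4NHSO4 (cat.), MeCN–DMM/aq. Na2B4O7–Na2EDTA buffer, 0 °C
Reagents that add atoms: Oxone (active component potassium peroxymonosulfate), [K+].[O-]S(=O)(=O)OO
Why: In this Shi asymmetric epoxidation the chiral dioxirane meets the trisubstituted olefin in the spiro transition state; the D-fructose ketone gives the (R)-epoxide of RCH2CH=CMe2 olefins, so its enantiomer should give the (S)-epoxide, and the olefin reacts far faster than the arene.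

**Step 6**
Reactants: 8 tert-butyl(2-{[(2S)-3,3-dimethyloxiran-2-yl]methyl}-3,4-dimethoxyphenoxy)dimethylsilane
Product: 10 2-[(2R)-4,5-dimethoxy-2,3-dihydro-1-benzofuran-2-yl]propan-2-ol, via epoxy phenoxide 9 (not isolated)
Conditions: TBAF, THF, 0 °C → rt
Reagents that add atoms: none
Why: Fluoride desilylation frees the phenoxide, which opens the epoxide under basic conditions by a Baldwin-favoured 5-exo-tet SN2 attack at the secondary carbon, inverting (S) to (R) and leaving the epoxide oxygen as the tertiary alcohol.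

**Step 7**
Reactants: 10 2-[(2R)-4,5-dimethoxy-2,3-dihydro-1-benzofuran-2-yl]propan-2-ol
Product: 11 2-[(2R)-7-bromo-4,5-dimethoxy-2,3-dihydro-1-benzofuran-2-yl]propan-2-ol
Conditions: NBS (1.0 equiv), MeCN, 0 °C, dark
Reagents that add atoms: N-bromosuccinimide, O=C1CCC(=O)N1Br
Why: In this electrophilic aromatic bromination C7 is ortho to the ring oxygen and para to the 4-OMe group while C6 is activated only by the 5-OMe group, the same orientation that sends bromine to C5 of 1,2,4-trimethoxybenzene.

**Step 8**
Reactants: 11 2-[(2R)-7-bromo-4,5-dimethoxy-2,3-dihydro-1-benzofuran-2-yl]propan-2-ol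
Product: 12 {2-[(2R)-7-bromo-4,5-dimethoxy-2,3-dihydro-1-benzofuran-2-yl]propan-2-yloxy}triethylsilane
Conditions: TESOTf, 2,6-lutidine, CH2Cl2, 0 °C
Reagents that add atoms: triethylsilyl trifluoromethanesulfonate, CC[Si](CC)(CC)OS(=O)(=O)C(F)(F)F
Why: Silyl triflate/lutidine silylation is the standard method for hindered tertiary alcohols and keeps a tertiary alkoxide from forming next to fluoroarenes and formate in steps 9 to 11.

**Step 9**
Reactants: 12 {2-[(2R)-7-bromo-4,5-dimethoxy-2,3-dihydro-1-benzofuran-2-yl]propan-2-yloxy}triethylsilane; 13 2',4',6'-trifluoroacetophenone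
Product: 14 1-(2,4,6-trifluorophenyl)-2-[(2R)-4,5-dimethoxy-2-(2-triethylsilyloxypropan-2-yl)-2,3-dihydro-1-benzofuran-7-yl]ethanone
Conditions: 13 (1.5 equiv), Pd2(dba)3 (2.5 mol%), Xantphos (6 mol%), K3PO4, toluene, 90 °C
Reagents that add atoms: 2',4',6'-trifluoroacetophenone 13, CC(=O)c1c(F)cc(F)cc1F
Why: In this Buchwald–Hartwig–Miura α-arylation of an aryl methyl ketone the weak heterogeneous base keeps the enolate concentration low, the di-ortho-substituted carbonyl is a poor aldol acceptor, and the more acidic, more hindered product enolate resists a second arylation.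

**Step 10**
Reactants: 14 1-(2,4,6-trifluorophenyl)-2-[(2R)-4,5-dimethoxy-2-(2-triethylsilyloxypropan-2-yl)-2,3-dihydro-1-benzofuran-7-yl]ethanone; 15 2,2,2-trifluoroethyl formate
Product: 18 3-[(2R)-4,5-dimethoxy-2-(2-triethylsilyloxypropan-2-yl)-2,3-dihydro-1-benzofuran-7-yl]-5,7-difluorochromen-4-one, via ketone enolate 16 (not isolated), via formyl ketone enolate 17 (not isolated)
Conditions: LiHMDS (1.1 equiv), THF, −78 °C; 15 (1.5 equiv), −78 °C → rt; DMPU, 50 °C
Reagents that add atoms: 2,2,2-trifluoroethyl formate 15, O=COCC(F)(F)F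
Why: LiHMDS turns 14 into enolate 16, a crossed Claisen condensation with the activated formate 15 forges C2–C3 at the benzylic carbon, and the released trifluoroethoxide is spent at once in deprotonating the much more acidic formyl ketone, so that 17 is the only competent nucleophile left while trifluoroethanol and HMDS stay neutral. After DMPU and gentle heating have loosened the lithium chelate, rotation about C3–C4 places the formyl oxygen of 17 over an ortho C–F carbon, where addition gives a Meisenheimer anion stabilised by the C4 carbonyl and the two other fluorines, and loss of fluoride as insoluble LiF (harmless to the TES ether) creates O1–C8a. The closest known chemistry is enolate formylation with trifluoroethyl formate combined with the base-induced closure of 2-fluoroaryl 1,3-dicarbonyl compounds to chromones, which parallels, with oxygen in place of nitrogen, the cycloaracylation used for 4-quinolones. Ring C closes as a six-membered ring by intramolecular addition–elimination, formally 6-endo-trig with respect to the C4a=C8a bond that relays the charge to the carbonyl group; no stereocentre is formed and benzofuran C2 lies far from every acidic site. The step needs C- over O-formylation, O- over C-arylation and ortho over para displacement: an enol formate is itself a formyl donor and drains into the stabilised anion 17, carbon attack on the ring would demand a four-membered ring, and the para carbon cannot be reached within the molecule. The two ortho fluorides are interchanged by rotation of the symmetric aryl group, so no regiochemical choice arises.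

**Step 11**
Reactants: 18 3-[(2R)-4,5-dimethoxy-2-(2-triethylsilyloxypropan-2-yl)-2,3-dihydro-1-benzofuran-7-yl]-5,7-difluorochromen-4-one
Product: 21 5,7-bis(benzyloxy)-3-[(2R)-2-(2-hydroxypropan-2-yl)-4,5-dimethoxy-2,3-dihydro-1-benzofuran-7-yl]chromen-4-one, via monobenzyloxy monofluoro isoflavone 19 (not isolated), via bis(benzyloxy) silyl ether 20 (not isolated)
Conditions: BnOH, NaH (3 equiv each), THF–DMF, 0 → 60 °C; then 2 M aq. HCl, rt
Reagents that add atoms: benzyl alcohol, OCc1ccccc1
Why: In this double nucleophilic aromatic substitution C7–F (para) and C5–F (ortho) are both conjugated with the C4 carbonyl through C4a and lie meta to each other, so the first benzyloxy group sits on no charge-bearing carbon of the second Meisenheimer adduct, while benzyloxide addition at C2 is reversible without water and the acidic quench re-closes any opened pyranone and hydrolyses the TES ether.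

**Step 12**
Reactants: 21 5,7-bis(benzyloxy)-3-[(2R)-2-(2-hydroxypropan-2-yl)-4,5-dimethoxy-2,3-dihydro-1-benzofuran-7-yl]chromen-4-one
Product: 22 5,7-dihydroxy-3-[(2R)-2-(2-hydroxypropan-2-yl)-4,5-dimethoxy-2,3-dihydro-1-benzofuran-7-yl]chromen-4-one (CNP0211379.1)
Conditions: H2 (1 atm), 10% Pd/C, EtOAc–EtOH, rt, stopped at full debenzylation
Reagents that add atoms: none
Why: Catalytic hydrogenolysis of aryl benzyl ethers is routine on isoflavones and runs faster than reduction of the C2=C3 bond, and neither the dihydrofuran C–O bond nor the tertiary alcohol is benzylic.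

**Compound list**
1 | 3,4-dimethoxyphenol | COc1ccc(O)cc1OC | starting material
2 | 1,2-dimethoxy-4-(methoxymethoxy)benzene | COCOc1ccc(OC)c(OC)c1 | intermediate
3 | prenyl bromide | CC(C)=CCBr | starting material
4 | [2,3-dimethoxy-6-(methoxymethoxy)phenyl]lithium | [Li]c1c(OCOC)ccc(OC)c1OC | intermediate
5 | 1,2-dimethoxy-4-(methoxymethoxy)-3-(3-methylbut-2-en-1-yl)benzene | COCOc1ccc(OC)c(OC)c1CC=C(C)C | intermediate
6 | 3,4-dimethoxy-2-(3-methylbut-2-en-1-yl)phenol | COc1ccc(O)c(CC=C(C)C)c1OC | intermediate
7 | tert-butyl[3,4-dimethoxy-2-(3-methylbut-2-en-1-yl)phenoxy]dimethylsilane | COc1ccc(O[Si](C)(C)C(C)(C)C)c(CC=C(C)C)c1OC | intermediate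
8 | tert-butyl(2-{[(2S)-3,3-dimethyloxiran-2-yl]methyl}-3,4-dimethoxyphenoxy)dimethylsilane | COc1ccc(O[Si](C)(C)C(C)(C)C)c(C[C@@H]2OC2(C)C)c1OC | intermediate
9 | tetrabutylammonium 2-{[(2S)-3,3-dimethyloxiran-2-yl]methyl}-3,4-dimethoxyphenoxide | CCCC[N+](CCCC)(CCCC)CCCC.COc1ccc([O-])c(C[C@@H]2OC2(C)C)c1OC | intermediate
10 | 2-[(2R)-4,5-dimethoxy-2,3-dihydro-1-benzofuran-2-yl]propan-2-ol | COc1ccc2c(c1OC)C[C@H](C(C)(C)O)O2 | intermediate
11 | 2-[(2R)-7-bromo-4,5-dimethoxy-2,3-dihydro-1-benzofuran-2-yl]propan-2-ol | COc1cc(Br)c2c(c1OC)C[C@H](C(C)(C)O)O2 | intermediate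
12 | {2-[(2R)-7-bromo-4,5-dimethoxy-2,3-dihydro-1-benzofuran-2-yl]propan-2-yloxy}triethylsilane | COc1cc(Br)c2c(c1OC)C[C@H](C(C)(C)O[Si](CC)(CC)CC)O2 | intermediate
13 | 2',4',6'-trifluoroacetophenone | CC(=O)c1c(F)cc(F)cc1F | starting material
14 | 1-(2,4,6-trifluorophenyl)-2-[(2R)-4,5-dimethoxy-2-(2-triethylsilyloxypropan-2-yl)-2,3-dihydro-1-benzofuran-7-yl]ethanone | COc1cc(CC(=O)c2c(F)cc(F)cc2F)c2c(c1OC)C[C@H](C(C)(C)O[Si](CC)(CC)CC)O2 | intermediate
15 | 2,2,2-trifluoroethyl formate | O=COCC(F)(F)F | starting material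
16 | lithium enolate of 14 | [Li+].COc1cc(C=C([O-])c2c(F)cc(F)cc2F)c2c(c1OC)C[C@H](C(C)(C)O[Si](CC)(CC)CC)O2 | intermediate
17 | lithium enolate of the α-formyl derivative of 14 (geometry mobile) | [Li+].COc1cc(C(=C[O-])C(=O)c2c(F)cc(F)cc2F)c2c(c1OC)C[C@H](C(C)(C)O[Si](CC)(CC)CC)O2 | intermediate
18 | 3-[(2R)-4,5-dimethoxy-2-(2-triethylsilyloxypropan-2-yl)-2,3-dihydro-1-benzofuran-7-yl]-5,7-difluorochromen-4-one | COc1cc(-c2coc3cc(F)cc(F)c3c2=O)c2c(c1OC)C[C@H](C(C)(C)O[Si](CC)(CC)CC)O2 | intermediate
19 | 7-benzyloxy-5-fluoro analogue of 18 | COc1cc(-c2coc3cc(OCc4ccccc4)cc(F)c3c2=O)c2c(c1OC)C[C@H](C(C)(C)O[Si](CC)(CC)CC)O2 | intermediate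
20 | 5,7-bis(benzyloxy)-3-[(2R)-4,5-dimethoxy-2-(2-triethylsilyloxypropan-2-yl)-2,3-dihydro-1-benzofuran-7-yl]chromen-4-one | COc1cc(-c2coc3cc(OCc4ccccc4)cc(OCc4ccccc4)c3c2=O)c2c(c1OC)C[C@H](C(C)(C)O[Si](CC)(CC)CC)O2 | intermediate
21 | 5,7-bis(benzyloxy)-3-[(2R)-2-(2-hydroxypropan-2-yl)-4,5-dimethoxy-2,3-dihydro-1-benzofuran-7-yl]chromen-4-one | COc1cc(-c2coc3cc(OCc4ccccc4)cc(OCc4ccccc4)c3c2=O)c2c(c1OC)C[C@H](C(C)(C)O)O2 | intermediate
22 | 5,7-dihydroxy-3-[(2R)-2-(2-hydroxypropan-2-yl)-4,5-dimethoxy-2,3-dihydro-1-benzofuran-7-yl]chromen-4-one (CNP0211379.1) | COc1cc(-c2coc3cc(O)cc(O)c3c2=O)c2c(c1OC)C[C@H](C(C)(C)O)O2 | target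

Total step count: 12. Longest linear sequence: 12 steps (1 → 22); compounds 3, 13 and 15 are purchased.

**Steps most likely to fail**

Step 11. Benzyloxide may add to C2 faster than to the C–F carbons and hold the material as a ring-opened phenoxide, whose ring A is too electron-rich for displacement. The second exchange may also stall, and long heating then invites loss of the C2 carbon by retro-Claisen cleavage. The fallback brings both benzyloxy groups in before ring C exists and keeps the same ring closure. It sets out from 12 and returns at 20.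
- Commercial 5-fluororesorcinol is C-acetylated (Ac2O, BF3·OEt2, heat) to 1-(2-fluoro-4,6-dihydroxyphenyl)ethanone F1.
- F1 is benzylated (BnBr, K2CO3, DMF) to 1-[2,4-bis(benzyloxy)-6-fluorophenyl]ethanone F2.
- F2 is joined to 12 by the α-arylation of step 9 to give the bis(benzyloxy) monofluoro deoxybenzoin F3.
- F3 is formylated with LiHMDS and 15 and worked up to the hydroxymethylene ketone F4.
- K2CO3 in hot DMF displaces the single ortho fluoride of F4 to give 20, which the aqueous HCl treatment of step 11 converts into 21.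

Step 9. The enolate of the fluorinated ketone may be consumed by intermolecular fluoride displacement or self-condensation before the arylpalladium species, which forms slowly from an electron-rich bromide, can capture it. The fallback builds the ketone by polar additions at low temperature. It sets out from 12 and returns at 14.
- Bromine–lithium exchange (n-BuLi, THF, −78 °C) gives the aryllithium F5.
- Allyl bromide with catalytic CuI converts F5 into the 7-allyl dihydrobenzofuran F6.
- Lemieux–Johnson cleavage (OsO4 cat., NaIO4, 2,6-lutidine) gives the arylacetaldehyde F7.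
- 1,3,5-Trifluorobenzene and n-BuLi at −78 °C give 2,4,6-trifluorophenyllithium F8, which adds to F7 to give the carbinol F9 as a mixture of epimers.
- Dess–Martin oxidation of F9 gives 14.

Step 10. Proton exchange may stall the formylation, or the chelated lithium enolate may not reach the conformer needed for closure, so that intermolecular attack on the fluoroarene takes over on heating. The fallback separates C1 insertion from closure and uses no strong base. It sets out from 14 and returns at 18.
- Condensation with DMF dimethyl acetal (toluene, 100 °C) gives the enaminone F10.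
- Buffered aqueous acetic acid hydrolyses F10 to the hydroxymethylene ketone F11, which is isolated.
- K2CO3 in DMF, with a non-chelating cation, closes F11 to 18.

**Further compounds**
F1 | step 11 | 1-(2-fluoro-4,6-dihydroxyphenyl)ethanone | CC(=O)c1c(O)cc(O)cc1F
F2 | step 11 | 1-[2,4-bis(benzyloxy)-6-fluorophenyl]ethanone | CC(=O)c1c(F)cc(OCc2ccccc2)cc1OCc1ccccc1
F3 | step 11 | 1-[2,4-bis(benzyloxy)-6-fluorophenyl]-2-[(2R)-4,5-dimethoxy-2-(2-triethylsilyloxypropan-2-yl)-2,3-dihydro-1-benzofuran-7-yl]ethanone | COc1cc(CC(=O)c2c(F)cc(OCc3ccccc3)cc2OCc2ccccc2)c2c(c1OC)C[C@H](C(C)(C)O[Si](CC)(CC)CC)O2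
F4 | step 11 | α-hydroxymethylene derivative of F3 | COc1cc(C(=CO)C(=O)c2c(F)cc(OCc3ccccc3)cc2OCc2ccccc2)c2c(c1OC)C[C@H](C(C)(C)O[Si](CC)(CC)CC)O2
F5 | step 9 | [(2R)-4,5-dimethoxy-2-(2-triethylsilyloxypropan-2-yl)-2,3-dihydro-1-benzofuran-7-yl]lithium | COc1cc([Li])c2c(c1OC)C[C@H](C(C)(C)O[Si](CC)(CC)CC)O2
F6 | step 9 | {2-[(2R)-7-allyl-4,5-dimethoxy-2,3-dihydro-1-benzofuran-2-yl]propan-2-yloxy}triethylsilane | COc1cc(CC=C)c2c(c1OC)C[C@H](C(C)(C)O[Si](CC)(CC)CC)O2
F7 | step 9 | 2-[(2R)-4,5-dimethoxy-2-(2-triethylsilyloxypropan-2-yl)-2,3-dihydro-1-benzofuran-7-yl]acetaldehyde | COc1cc(CC=O)c2c(c1OC)C[C@H](C(C)(C)O[Si](CC)(CC)CC)O2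
F8 | step 9 | 2,4,6-trifluorophenyllithium | [Li]c1c(F)cc(F)cc1F
F9 | step 9 | 1-(2,4,6-trifluorophenyl)-2-[(2R)-4,5-dimethoxy-2-(2-triethylsilyloxypropan-2-yl)-2,3-dihydro-1-benzofuran-7-yl]ethanol (carbinol epimers) | COc1cc(CC(O)c2c(F)cc(F)cc2F)c2c(c1OC)C[C@H](C(C)(C)O[Si](CC)(CC)CC)O2
F10 | step 10 | α-(dimethylaminomethylene) derivative of 14 | COc1cc(C(=CN(C)C)C(=O)c2c(F)cc(F)cc2F)c2c(c1OC)C[C@H](C(C)(C)O[Si](CC)(CC)CC)O2
F11 | step 10 | α-hydroxymethylene derivative of 14 (neutral enol) | COc1cc(C(=CO)C(=O)c2c(F)cc(F)cc2F)c2c(c1OC)C[C@H](C(C)(C)O[Si](CC)(CC)CC)O2
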